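At 25 °C, over 5.00 d, larch with 9.4 µM of free enzyme brought its substrate down to 60.6% of the charge, and oak with 28 µM brought it down to 17.0%. Target and substrate in oak still summed to 98.9%, so I treated substrate as passing straight to target.

| flask | substrate | free enzyme | temperature | remark | time |
|---|---|---|---|---|---|
| larch | 28 mM | 9.4 µM | 25 °C | run made earlier |  |
| oak | 28 mM | 28 µM | 25 °C | run made earlier |  |
| green | 28 mM | 14 µM | 25 °C |  | 8.0 d |
| amber | 80 mM | 14 µM | 25 °C |  | 8.0 d |

| run | time / d | target / % | substrate / % |
|---|---|---|---|
| larch | 0.417 | 2.8 | 96.3 |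
| larch | 0.625 | 6.4 | 93.9 |
| larch | 0.833 | 7.0 | 91.9 |
| larch | 1.25 | 9.9 | 87.5 |
| larch | 2.08 | 16.3 | 80.6 |
| larch | 3.00 | 24.4 | 75.2 |
| larch | 5.00 | 39.9 | 60.6 |
| oak | 0.250 | 8.1 | 93.7 |
| oak | 0.833 | 21.3 | 77.8 |
| oak | 1.25 | 29.6 | 69.8 |
| oak | 2.08 | 47.6 | 53.0 |
| oak | 3.00 | 63.7 | 38.4 |
| oak | 4.00 | 72.7 | 25.3 |
| oak | 5.00 | 81.9 | 17.0 |

(scatter of a reading: 1 percentage point)

1. which of the two ends with the higher amount of target, in percent of the substrate charged ("neither" if they lie within 2 percentage points) (green / amber / neither)
2. target at the end, in percent of the substrate charged, green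
3. target at the end, in percent of the substrate charged, amber

- the numbers in the tables scatter by 1 percentage point (one standard deviation)

I took enzyme multiplied by time as the dose. Green's dose of 112 µM·d matches oak's at 4.00 d, 112 µM·d, on the same charge, and oak read 72.7% there, so I expected about that for green.

Amber gets the same dose on 80 mM, so I needed a law that sees the charge. I used the integrated Michaelis–Menten form: substrate used, plus K times the logarithm of starting over present substrate, equals a capacity times the dose. Larch's last reading gave 11.0 mM used, a logarithm of 0.501 and a dose of 47.0 µM·d. Oak's gave 23.2 mM, 1.77 and 140 µM·d. These two readings, with their scatter, put K, the substrate level at which half of the enzyme is busy (the Michaelis constant), at 34.4 mM. Amber's dose then corresponds to 67.3 mM of substrate turned with the enzyme fully busy.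

The busy share is [S]/(K+[S]), but [S] depends on the answer, so I went round. The starting share of 70.0% gave 47.1 mM of target. That put mean substrate at 56.5 mM, the share at 62.2% and target at 41.8 mM. Another round, from 59.1 mM, gave 63.2% and 42.6 mM, which is 53.2% of amber's charge. I therefore put green ahead, with more target in percent.

The forecast said green, with 74% for green and 51% for amber, a little below my figure for amber. Of the runs it said: “The apparent first-order constant rises as substrate falls, showing partial saturation and no enzyme decay”.

The flasks gave 73.9% for green and 54.8% for amber, so green ended higher, as forecast.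

    free enzyme → unfolded enzyme (k = 1.30 × 10⁻⁶ min⁻¹, Ea = 275 kJ mol⁻¹)
    substrate + free enzyme ⇌ complex (K = 24.0 L mol⁻¹, k = 1600 L mol⁻¹ min⁻¹, Ea = 46.0 kJ mol⁻¹, ΔH = 17.0 kJ mol⁻¹)
    complex → free enzyme + target (k = 0.480 min⁻¹, Ea = 86.0 kJ mol⁻¹)
    (constants at 25 °C)

A neighbour of amber charged with 48 mM has the same dose, and the same rounds give 39.2 mM, 30.4 mM, 32.9 mM and 32.2 mM, or 67.1% of its charge, where that flask gave 66.1%. In amber, the forward binding step alone gives substrate a half-life of 0.97 h at 8.00 d, far shorter than the 8.0 d run. Complex was made and used up, each taken net, at a ratio of 1.00 at that time, and K with amber's 45% of substrate left gives a busy share of 51.1%, where complex held 46.0% of the catalyst charged at 8.00 d.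

The numbers in the tables come from a simulation for substances that don't exist; scatter was added.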